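**Plan** (germacrane numbering: ring C1–C10; C14 = ester carbon on C10; C15 = methyl on C4; lactone O6–C12(=O)–C11(=C13)–C7)
Cuts: first the O8 and O9 acyl groups and the 4,5-epoxide oxygen, then C9–C10, and last C6–C7 together with O6–C12.
Enabling feature: inside the ten-membered ring the C9 carbinol sits on C10, the α-carbon of the C1=C10–C14 enoate. This is a Morita–Baylis–Hillman motif, so it maps onto a C1≡C10 ynoate and a C9 aldehyde.
Forward: fragment A is an enal ynoate (C1–C6, C10, C14, C15) from geranyl acetate. Fragment B is an allylboronate (C7–C9, C11–C13) from (R)-solketal. They are joined at C6–C7 and the γ-lactone closes in the same flask; the carbocycle then closes at C9–C10, and the oxirane comes last.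
Stereochemistry: C8 comes from the chiral pool. C6 and C7 come from the chair allylboration, where the boronate geometry gives the trans lactone and C8 chooses the face. C9 comes from Felkin–Anh attack anti to the C8 silyloxy group.
The C1=C10 geometry comes from the iodoallenolate and a retentive deiodination, and C4/C5 from peripheral epoxidation of the E-olefin.

Key step: step 13

Remark: geranyl acetate, (R)-solketal, 2-(iodomethyl)pinacolborane and the Ohira–Bestmann reagent are taken as commercial. The CIP letters at C6 and C7 change along the route only because substituent priorities change; the spatial arrangement does not.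

Step 1
Reactants: 1 geranyl acetate
Product: 2 (2E)-3-methyl-6-oxohex-2-en-1-yl acetate
Conditions: O3 (1 equiv, Sudan Red 7B end point), CH2Cl2, −78 °C; Me2S, −78 °C → rt
Reagents that add atoms: ozone [O-][O+]=O
Why: Chemoselective ozonolysis with reductive work-up: the electron-rich isopropylidene olefin is consumed first because the 2,3-olefin is deactivated by the allylic acetoxy group, so the E-configured C4=C5 unit survives.

Step 2
Reactants: 2 (2E)-3-methyl-6-oxohex-2-en-1-yl acetate
Product: 4 (2E)-3-methylhept-2-en-6-yn-1-ol, via enynyl acetate 3 (not isolated)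
Conditions: dimethyl (1-diazo-2-oxopropyl)phosphonate, K2CO3, MeOH, 0 °C → rt
Reagents that add atoms: dimethyl (1-diazo-2-oxopropyl)phosphonate COP(=O)(OC)C(=[N+]=[N-])C(C)=O
Why: Ohira–Bestmann homologation adds the alkyne carbon C10 to the C1 aldehyde, and the same K2CO3/MeOH medium methanolyses the allylic acetate, which saves a separate deprotection.

Step 3
Reactants: 4 (2E)-3-methylhept-2-en-6-yn-1-ol
Product: 5 methyl (6E)-8-hydroxy-6-methyloct-6-en-2-ynoate
Conditions: PdCl2 (5 mol %), CuCl2 (2.5 equiv), NaOAc (2.5 equiv), CO (1 atm), MeOH, rt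
Reagents that add atoms: carbon monoxide [C-]#[O+]; methanol CO
Why: Palladium-catalysed oxidative methoxycarbonylation of a terminal alkyne (alkynylpalladium formation on divalent palladium, CO insertion, methanolysis, reoxidation by CuCl2) installs C14 without strong base, so the free allylic alcohol and the trisubstituted olefin are left alone.

Step 4
Reactants: 5 methyl (6E)-8-hydroxy-6-methyloct-6-en-2-ynoate
Product: 6 methyl (6E)-6-methyl-8-oxooct-6-en-2-ynoate (fragment A, aldehyde carbon = C6)
Conditions: MnO2 (activated, excess), CH2Cl2, rt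
Reagents that add atoms: none
Why: MnO2 oxidation is selective for the allylic alcohol and keeps the E geometry of the 3-methyl-2-enal, while the ynoate is inert.

Step 5
Reactants: 7 (R)-solketal
Product: 8 (4S)-2,2-dimethyl-1,3-dioxolane-4-carbaldehyde
Conditions: (COCl)2, DMSO, CH2Cl2, −78 °C; Et3N, −78 → 0 °C; used crude
Reagents that add atoms: none
Why: Swern oxidation delivers the configurationally sensitive α-alkoxy aldehyde without epimerisation when it is kept cold and used at once; its stereocentre, taken from the chiral pool, becomes C8 of the target.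

Step 6
Reactants: 8 (4S)-2,2-dimethyl-1,3-dioxolane-4-carbaldehyde
Product: 9 (4R)-4-(2,2-dibromoethenyl)-2,2-dimethyl-1,3-dioxolane
Conditions: CBr4, PPh3, CH2Cl2, 0 °C
Reagents that add atoms: carbon tetrabromide BrC(Br)(Br)Br
Why: Dibromoolefination with the ylide from CBr4 and PPh3 (first half of the Corey–Fuchs sequence) is routine for glyceraldehyde acetonide and does not touch C8.

Step 7
Reactants: 9 (4R)-4-(2,2-dibromoethenyl)-2,2-dimethyl-1,3-dioxolane
Product: 11 methyl 3-[(4R)-2,2-dimethyl-1,3-dioxolan-4-yl]prop-2-ynoate, via lithium acetylide 10 (not isolated)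
Conditions: n-BuLi (2.1 equiv), THF, −78 °C; ClCO2Me, −78 → 0 °C
Reagents that add atoms: methyl chloroformate COC(=O)Cl
Why: Second half of the Corey–Fuchs sequence: lithium–bromine exchange, loss of LiBr with 1,2-shift and deprotonation give acetylide 10, which is C-acylated by the chloroformate to bring in C12.

Step 8
Reactants: 11 methyl 3-[(4R)-2,2-dimethyl-1,3-dioxolan-4-yl]prop-2-ynoate
Product: 13 methyl (2Z)-3-[(4R)-2,2-dimethyl-1,3-dioxolan-4-yl]-2-[(4,4,5,5-tetramethyl-1,3,2-dioxaborolan-2-yl)methyl]prop-2-enoate (fragment B), via alkenylalane 12 (not isolated)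
Conditions: i-Bu2AlH, HMPA, THF, 0 °C; 11, 0 °C; ICH2Bpin, 0 °C → rt
Reagents that add atoms: 2-(iodomethyl)-4,4,5,5-tetramethyl-1,3,2-dioxaborolane ICB1OC(C)(C)C(C)(C)O1
Why: Conjugate syn-hydroalumination of an alkynoate by the i-Bu2AlH–HMPA complex puts hydrogen on C7 and aluminium on C11, and alkylation of alane 12 with the iodomethylboronate with retention is the established entry to 2-alkoxycarbonyl allylboronates, here with C8 cis to the ester and trans to CH2B.

Step 9
Reactants: 6 methyl (6E)-6-methyl-8-oxooct-6-en-2-ynoate; 13 allylboronate (fragment B)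
Product: 15 methyl (6E)-7-{(2R,3S)-3-[(4R)-2,2-dimethyl-1,3-dioxolan-4-yl]-4-methylidene-5-oxooxolan-2-yl}-6-methylhept-6-en-2-ynoate (trans lactone; 6R,7S,8R), via O-boryl hydroxy ester 14 (not isolated)
Conditions: Sc(OTf)3 (10 mol %), toluene, 0 °C → rt; aqueous work-up
Reagents that add atoms: none
Why: Lewis acid-catalysed allylboration through a closed chair transition state followed by lactonisation of borate 14: the boronate geometry (C8 trans to CH2B) is translated into the anti adduct and thus the trans-6,7-lactone, while the face of C7 is chosen by C8, because allylic 1,3-strain with the cis ester holds H8 in the olefin plane and the aldehyde then approaches anti to the C8–O bond, on the side remote from the acetal methyl groups.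

Step 10
Reactants: 15 lactone acetonide
Product: 16 methyl (6E)-7-{(2R,3R)-3-[(1R)-1,2-dihydroxyethyl]-4-methylidene-5-oxooxolan-2-yl}-6-methylhept-6-en-2-ynoate
Conditions: AcOH–H2O–THF (4:1:1), 40 °C
Reagents that add atoms: none
Why: Mild acid hydrolysis of a terminal acetonide; the weakly acidic medium leaves ynoate and α-methylene lactone intact and is too mild to move the lactone from O6 to O8.

Step 11
Reactants: 16 8,9-diol
Product: 17 methyl (6E)-7-{(2R,3S)-3-[(1R)-1,2-bis(triethylsilyloxy)ethyl]-4-methylidene-5-oxooxolan-2-yl}-6-methylhept-6-en-2-ynoate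
Conditions: Et3SiOTf (2.4 equiv), 2,6-lutidine, CH2Cl2, −78 °C
Reagents that add atoms: triethylsilyl triflate CC[Si](CC)(CC)OS(=O)(=O)C(F)(F)F
Why: Silylation with the silyl triflate and the non-nucleophilic base 2,6-lutidine is fast at low temperature and avoids imidazole or DMAP, which would add to the ynoate.

Step 12
Reactants: 17 bis(triethylsilyl) ether
Product: 18 methyl (6E)-6-methyl-7-{(2R,3S)-4-methylidene-5-oxo-3-[(1R)-2-oxo-1-(triethylsilyloxy)ethyl]oxolan-2-yl}hept-6-en-2-ynoate (ynoate aldehyde)
Conditions: (COCl)2 (4 equiv), DMSO (8 equiv), CH2Cl2, −78 → −40 °C; Et3N, −78 → −20 °C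
Reagents that add atoms: none
Why: Under Swern conditions a primary triethylsilyl ether is cleaved by the chlorosulfonium salt and oxidised directly to the aldehyde whereas the secondary one persists, a known selective oxidative desilylation that frees the C9 aldehyde without a free-alcohol stage and without epimerising C8.

Step 13
Reactants: 18 ynoate aldehyde
Product: 20 methyl (1(10)Z,4E,6R,7S,8R,9S)-9-hydroxy-1-iodo-8-(triethylsilyloxy)germacra-1(10),4,11(13)-trien-12,6-olid-14-oate, via magnesium iodoallenolate 19 (not isolated)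
Conditions: MgI2 (3 equiv), CH2Cl2, 0 °C, 18 added by syringe pump over 12 h (final 1 mM); pH 7 buffer
Reagents that add atoms: magnesium iodide [Mg+2].[I-].[I-]
Why: Proposed new method: MgI2 binds the ynoate carbonyl, iodide adds to C1, and the magnesium β-iodoallenolate 19 attacks the magnesium-bound C9 aldehyde through C10; this is the intramolecular form of the intermolecular MgI2- or Et2AlI-promoted halo-aldol (β-iodo Morita–Baylis–Hillman) reaction of alkynoates, which has not been shown for a β-alkyl ynoate in a medium-ring closure. The ten-membered carbocycle closes in a 10-exo-trig mode at the aldehyde (enolexo with respect to the C10=C14 allenolate bond), and slow addition at high dilution has to hold back the bimolecular aldol. C9 is the only new stereocentre and is set by polar Felkin–Anh attack anti to the C8–OSiEt3 bond, the non-chelating silyl ether keeping magnesium off O8, which gives the 8,9-anti (9S) carbinol. The olefin geometry is decided when the aldehyde enters in the plane of the two C1 substituents: it comes from the side of the C2 tether and away from the bulky iodine, so that iodine ends cis to the ester and C2 cis to C9. Chemoselectivity rests on the far higher acceptor strength of the ynoate compared with the α-methylene lactone, to which iodide adds only reversibly and from which no aldehyde is within reach, and on the reversibility of iodide addition, which returns unproductive allenolate to 18.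

Step 14
Reactants: 20 iodo enoate alcohol
Product: 21 methyl (1(10)E,4E,6R,7S,8R,9S)-9-hydroxy-8-(triethylsilyloxy)germacra-1(10),4,11(13)-trien-12,6-olid-14-oate
Conditions: Pd(PPh3)4 (5 mol %), Bu3SnH (1.1 equiv, slow addition), THF, 0 °C → rt
Reagents that add atoms: none
Why: Palladium-catalysed hydrodehalogenation (oxidative addition of the alkenyl iodide to zerovalent palladium, hydride transfer from tin, reductive elimination) runs with retention of olefin geometry, is much faster than hydrometalation of the acrylate units or ionisation of the allylic C6–O bond, and is placed before acetylation because a C9 acetate would be an ionisable allylic ester.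

Step 15
Reactants: 21 C9 alcohol
Product: 22 methyl (1(10)E,4E,6R,7S,8R,9S)-9-acetoxy-8-(triethylsilyloxy)germacra-1(10),4,11(13)-trien-12,6-olid-14-oate
Conditions: Ac2O, pyridine, DMAP (cat.), CH2Cl2, 0 °C
Reagents that add atoms: acetic anhydride CC(=O)OC(C)=O
Why: DMAP-catalysed acetylation of the only free hydroxyl group; C9 keeps its configuration because only the O–H bond reacts.

Step 16
Reactants: 22 C9 acetate
Product: 23 methyl (1(10)E,4E,6R,7R,8R,9S)-9-acetoxy-8-hydroxygermacra-1(10),4,11(13)-trien-12,6-olid-14-oate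
Conditions: HF·pyridine, pyridine, THF, 0 °C
Reagents that add atoms: none
Why: Fluoride-driven desilylation in the buffered, weakly acidic HF·pyridine medium generates no alkoxide, which suppresses acetyl migration from O9 to O8 and relactonisation.

Step 17
Reactants: 23 C8 alcohol
Product: 24 methyl (1(10)E,4E,6R,7S,8R,9S)-9-acetoxy-8-(methacryloyloxy)germacra-1(10),4,11(13)-trien-12,6-olid-14-oate
Conditions: methacrylic anhydride, Et3N, DMAP, CH2Cl2, 0 °C → rt
Reagents that add atoms: methacrylic anhydride C=C(C)C(=O)OC(=O)C(C)=C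
Why: DMAP-catalysed acylation with the anhydride at low temperature is expected to outrun acetyl migration and puts the methacrylate on O8 with retention at C8.

Step 18
Reactants: 24 4,5-olefin
Product: 25 target, methyl (1(10)E,4R,5R,6S,7R,8R,9S)-9-acetoxy-4,5-epoxy-8-(methacryloyloxy)germacra-1(10),11(13)-dien-12,6-olid-14-oate
Conditions: m-CPBA (1.1 equiv), CH2Cl2, 0 °C
Reagents that add atoms: 3-chloroperbenzoic acid O=C(OO)c1cccc(Cl)c1
Why: Prilezhaev epoxidation: C4=C5 is the only olefin not conjugated with a carbonyl group, allylic 1,3-strain between C15 and C6 holds H6 in the olefin plane so that the ring (C7 side) covers the inner face, and the peracid attacks the outer face on the O6 side, which together with the E geometry gives the (4R,5R)-trans-epoxide.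

**Compound list**
1 | geranyl acetate | CC(C)=CCC/C(C)=C/COC(C)=O | starting material
2 | (2E)-3-methyl-6-oxohex-2-en-1-yl acetate | O=CCC/C(C)=C/COC(C)=O | intermediate
3 | (2E)-3-methylhept-2-en-6-yn-1-yl acetate (not isolated) | C#CCC/C(C)=C/COC(C)=O | intermediate
4 | (2E)-3-methylhept-2-en-6-yn-1-ol | C#CCC/C(C)=C/CO | intermediate
5 | methyl (6E)-8-hydroxy-6-methyloct-6-en-2-ynoate | COC(=O)C#CCC/C(C)=C/CO | intermediate
6 | methyl (6E)-6-methyl-8-oxooct-6-en-2-ynoate | COC(=O)C#CCC/C(C)=C/C=O | intermediate
7 | (R)-solketal, [(4R)-2,2-dimethyl-1,3-dioxolan-4-yl]methanol | OC[C@@H]1COC(C)(C)O1 | starting material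
8 | (4S)-2,2-dimethyl-1,3-dioxolane-4-carbaldehyde | O=C[C@@H]1COC(C)(C)O1 | intermediate
9 | (4R)-4-(2,2-dibromoethenyl)-2,2-dimethyl-1,3-dioxolane | BrC(Br)=C[C@@H]1COC(C)(C)O1 | intermediate
10 | lithium acetylide of (4R)-4-ethynyl-2,2-dimethyl-1,3-dioxolane (not isolated) | [Li]C#C[C@@H]1COC(C)(C)O1 | intermediate
11 | methyl 3-[(4R)-2,2-dimethyl-1,3-dioxolan-4-yl]prop-2-ynoate | COC(=O)C#C[C@@H]1COC(C)(C)O1 | intermediate
12 | methyl (2E)-2-(diisobutylalumanyl)-3-[(4R)-2,2-dimethyl-1,3-dioxolan-4-yl]prop-2-enoate (not isolated) | COC(=O)/C([Al](CC(C)C)CC(C)C)=C\[C@@H]1COC(C)(C)O1 | intermediate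
13 | methyl (2Z)-3-[(4R)-2,2-dimethyl-1,3-dioxolan-4-yl]-2-[(pinacolboryl)methyl]prop-2-enoate | COC(=O)/C(CB1OC(C)(C)C(C)(C)O1)=C\[C@@H]1COC(C)(C)O1 | intermediate
14 | O6-pinacolboryl anti hydroxy ester, open form of 15 (not isolated) | CC1(C)OC[C@H](O1)[C@H]([C@H](OB2OC(C)(C)C(C)(C)O2)/C=C(\C)CCC#CC(=O)OC)C(=C)C(=O)OC | intermediate
15 | trans α-methylene lactone, 8,9-acetonide, ynoate (6R,7S,8R) | CC1(C)OC[C@H](O1)[C@H]2C(=C)C(=O)O[C@@H]2/C=C(\C)CCC#CC(=O)OC | intermediate
16 | trans α-methylene lactone, 8,9-diol, ynoate (6R,7R,8R) | OC[C@H](O)[C@H]1C(=C)C(=O)O[C@@H]1/C=C(\C)CCC#CC(=O)OC | intermediate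
17 | trans α-methylene lactone, 8,9-bis(triethylsilyl) ether, ynoate (6R,7S,8R) | CC[Si](CC)(CC)OC[C@H](O[Si](CC)(CC)CC)[C@H]1C(=C)C(=O)O[C@@H]1/C=C(\C)CCC#CC(=O)OC | intermediate
18 | ynoate aldehyde, C9 aldehyde with C8 triethylsilyl ether (6R,7S,8R) | O=C[C@H](O[Si](CC)(CC)CC)[C@H]1C(=C)C(=O)O[C@@H]1/C=C(\C)CCC#CC(=O)OC | intermediate
19 | magnesium β-iodoallenolate of 18 (not isolated) | O=C[C@H](O[Si](CC)(CC)CC)[C@H]1C(=C)C(=O)O[C@@H]1/C=C(\C)CCC(I)=C=C(OC)O[Mg]I | intermediate
20 | ten-membered β-iodo enoate C9 alcohol (1(10)Z,4E,6R,7S,8R,9S) | CC[Si](CC)(CC)O[C@@H]1[C@H]2C(=C)C(=O)O[C@@H]2/C=C(\C)CC/C(I)=C(/C(=O)OC)[C@@H]1O | intermediate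
21 | ten-membered enoate C9 alcohol (1(10)E,4E,6R,7S,8R,9S) | CC[Si](CC)(CC)O[C@@H]1[C@H]2C(=C)C(=O)O[C@@H]2/C=C(\C)CC/C=C(/C(=O)OC)[C@@H]1O | intermediate
22 | C9 acetate, C8 triethylsilyl ether (6R,7S,8R,9S) | CC[Si](CC)(CC)O[C@@H]1[C@H]2C(=C)C(=O)O[C@@H]2/C=C(\C)CC/C=C(/C(=O)OC)[C@@H]1OC(C)=O | intermediate
23 | C9 acetate, C8 alcohol (6R,7R,8R,9S) | O[C@@H]1[C@H]2C(=C)C(=O)O[C@@H]2/C=C(\C)CC/C=C(/C(=O)OC)[C@@H]1OC(C)=O | intermediate
24 | C9 acetate, C8 methacrylate, 4,5-olefin (6R,7S,8R,9S) | C=C(C)C(=O)O[C@@H]1[C@H]2C(=C)C(=O)O[C@@H]2/C=C(\C)CC/C=C(/C(=O)OC)[C@@H]1OC(C)=O | intermediate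
25 | CNP0153978.4 (4R,5R,6S,7R,8R,9S) | C=C(C)C(=O)O[C@@H]1[C@H]2C(=C)C(=O)O[C@@H]2[C@H]2O[C@]2(C)CC/C=C(/C(=O)OC)[C@@H]1OC(C)=O | target

Total step count: 18. Longest linear sequence: 14 steps (steps 1–4 or steps 5–8, then steps 9–18).

**Steps most likely to fail**

Step 13.
- What may go wrong: intermolecular aldol addition and oligomerisation; plain hydroiodination of the ynoate without ring closure; erosion of Felkin–Anh control by strain in the cyclic transition state; leakage to the ring-trans olefin geometry.
- Fallback: it keeps the C9–C10 bond but makes it from a preformed C10 alkenyl metal. It sets out from 17 and comes back at 21, so step 14 falls away.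
- Ruthenium-catalysed trans-hydrostannation of the ynoate ([Cp*RuCl]4, Bu3SnH, CH2Cl2) should place tin on C10 and hydrogen on C1 from opposite sides, giving the C10-stannyl enoate F1.
- Iododestannylation (I2, CH2Cl2, 0 °C) gives, with retention, the C10-iodo enoate F2, in which C2 is cis to iodine.
- The selective Swern oxidation of step 12 then gives the iodo enoate aldehyde F3.
- An intramolecular Nozaki–Hiyama–Kishi reaction (CrCl2, NiCl2 cat., DMSO–THF, high dilution) closes the ring to 21.

Step 9.
- What may go wrong: poor discrimination between the two faces of C7 by the C8 stereocentre, and sluggish addition of the electron-poor boronate to a conjugated aldehyde.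
- Fallback: the C6–C7 bond is made with an allylchromium reagent and the lactone carbonyl is brought in afterwards. It sets out from 8 and 6 and comes back at 15.
- Wittig reaction of 8 with ethyl bromo(triphenylphosphoranylidene)acetate gives the (Z)-α-bromo enoate F4.
- Reduction with i-Bu2AlH gives the bromoallylic alcohol F5, and CBr4/PPh3 gives the allylic bromide F6, in which C8 already stands trans to CH2Br.
- With CrCl2 in THF at 0 °C (Nozaki–Hiyama allylation; divalent chromium inserts only into the allylic C–Br bond) and 6, the anti, Felkin–Anh-type bromovinyl homoallylic alcohol F7 is expected. This selectivity pattern is established for dioxolane-bearing allylic bromides.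
- Carbonylative lactonisation (Pd(PPh3)4, CO, Et3N, MeCN) closes the α-methylene lactone 15.

Step 8.
- What may go wrong: competing 1,2-reduction of the ester, loss of olefin geometry through the aluminium allenolate before alkylation, and slow alkylation of the alane.
- Fallback: hydrometalation, halogenation and C–C coupling are carried out as separate operations. It sets out from 11 and comes back at 13.
- Palladium-catalysed syn-hydrostannation (Pd(PPh3)4, Bu3SnH, THF) gives the α-stannyl enoate F8.
- Iododestannylation gives the α-iodo enoate F9 with retention.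
- Negishi coupling with (pinacolboryl)methylzinc iodide, made from ICH2Bpin and zinc dust (Pd(PPh3)4, THF), gives 13 with the geometry fixed at the stannane stage.

**Further compounds**
F1 | step 13 | 17 with the ynoate replaced by a (1(10)Z)-C10-tributylstannyl enoate | CC[Si](CC)(CC)OC[C@H](O[Si](CC)(CC)CC)[C@H]1C(=C)C(=O)O[C@@H]1/C=C(\C)CC/C=C(/C(=O)OC)[Sn](CCCC)(CCCC)CCCC
F2 | step 13 | 17 with the ynoate replaced by a (1(10)Z)-C10-iodo enoate | CC[Si](CC)(CC)OC[C@H](O[Si](CC)(CC)CC)[C@H]1C(=C)C(=O)O[C@@H]1/C=C(\C)CC/C=C(/C(=O)OC)I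
F3 | step 13 | C9 aldehyde with C8 triethylsilyl ether and (1(10)Z)-C10-iodo enoate | O=C[C@H](O[Si](CC)(CC)CC)[C@H]1C(=C)C(=O)O[C@@H]1/C=C(\C)CC/C=C(/C(=O)OC)I
F4 | step 9 | ethyl (2Z)-2-bromo-3-[(4R)-2,2-dimethyl-1,3-dioxolan-4-yl]prop-2-enoate | CCOC(=O)/C(Br)=C/[C@@H]1COC(C)(C)O1
F5 | step 9 | (2Z)-2-bromo-3-[(4R)-2,2-dimethyl-1,3-dioxolan-4-yl]prop-2-en-1-ol | OC/C(Br)=C/[C@@H]1COC(C)(C)O1
F6 | step 9 | (4R)-4-[(1Z)-2,3-dibromoprop-1-en-1-yl]-2,2-dimethyl-1,3-dioxolane | BrC/C(Br)=C/[C@@H]1COC(C)(C)O1
F7 | step 9 | anti homoallylic alcohol with C11 vinyl bromide, 8,9-acetonide and ynoate | CC1(C)OC[C@H](O1)[C@H]([C@H](O)/C=C(\C)CCC#CC(=O)OC)C(Br)=C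
F8 | step 8 | methyl (2E)-3-[(4R)-2,2-dimethyl-1,3-dioxolan-4-yl]-2-(tributylstannyl)prop-2-enoate | COC(=O)/C([Sn](CCCC)(CCCC)CCCC)=C\[C@@H]1COC(C)(C)O1
F9 | step 8 | methyl (2E)-3-[(4R)-2,2-dimethyl-1,3-dioxolan-4-yl]-2-iodoprop-2-enoate | COC(=O)/C(I)=C\[C@@H]1COC(C)(C)O1
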